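## Retrosynthetic overview

1. The target is a bicyclo[3.3.1]nonane (C1 is the bridgehead next to the quaternary C8, C9 the bridging ketone). The endo C7 prenyl group is made last from an exocyclic C7=CH2 by exo-face hydroboration and B-alkyl Suzuki coupling, followed by desilylation.
2. Key disconnection: C5–C6 and C1–C8 are cut together, so ring B (C1, C9, C5, C6, C7, C8) is annulated in one operation onto the flat aromatic precursor of ring A.
3. Enabling feature: C1–C9–C5 are three contiguous carbons of ring A (C1–C2–C3–C4–C5–C9), which is a dearomatized 2-aroyl-4,6-diprenylphloroglucinol. Its two prenyl-bearing ring carbons flank the C9 oxygen, are both nucleophilic and have enantiotopic faces. C6–C7–C8 maps onto a geometrically defined α-(acetoxymethyl) enal (allylic acetate carbon = C6, enal β-carbon = C8, formyl carbon = later C1' of the C7 prenyl group).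
4. Ring order: ring A is bought as phloroglucinol and acylated (Hoesch) and prenylated; ring B is the only ring made (step 6). The enal comes from but-2-yn-1-ol by syn-carbomagnesiation and formylation.

Key step: step 6

Assumption: which antipode of the Trost ligand gives the required sense of allylation cannot be predicted; the first run settles the choice. The stereochemical assignments (C7 prenyl endo, C8 methyl anti to C2) were derived by hand from the target SMILES, and all descriptors refer to the C4-enol tautomer drawn there.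

## Route

Step 1
Reactants: 1 benzene-1,3,5-triol (phloroglucinol); 2 3-hydroxybenzonitrile
Product: 4 (3-hydroxyphenyl)(2,4,6-trihydroxyphenyl)methanone, via ketiminium chloride 3 (not isolated)
Conditions: ZnCl2, HCl (g), Et2O, 0 °C; then H2O, 100 °C
Reagents that add atoms: water, O
Why: Houben–Hoesch acylation, in which the activated nitrile attacks the very electron-rich phloroglucinol once (the ketiminium salt deactivates the ring) and hydrolysis gives the aryl ketone.

Step 2
Reactants: 4 (3-hydroxyphenyl)(2,4,6-trihydroxyphenyl)methanone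
Product: 5 (3-hydroxyphenyl)[2,4,6-trihydroxy-3,5-bis(3-methylbut-2-en-1-yl)phenyl]methanone
Conditions: prenyl bromide (2.1 equiv), KOH (10% aq), 0 °C
Reagents that add atoms: 1-bromo-3-methylbut-2-ene, CC(C)=CCBr
Why: C-alkylation of an acylphloroglucinolate in water (a known double C-prenylation at the two free ring carbons), which should outrun O-alkylation of the isolated meta-phenol when the bromide is limiting.

Step 3
Reactants: 5 (3-hydroxyphenyl)[2,4,6-trihydroxy-3,5-bis(3-methylbut-2-en-1-yl)phenyl]methanone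
Product: 6 [2,4,6-trihydroxy-3,5-bis(3-methylbut-2-en-1-yl)phenyl]{3-[tri(propan-2-yl)silyloxy]phenyl}methanone
Conditions: i-Pr3SiCl (1.05 equiv), imidazole, DMF, 0 °C
Reagents that add atoms: chlorotri(propan-2-yl)silane, CC(C)[Si](Cl)(C(C)C)C(C)C
Why: Silyl ether formation under steric control, since the bulky chloride should reach only the unhindered 3'-OH while the three ring hydroxyls are flanked by prenyl groups or hydrogen-bonded to the carbonyl.

Step 4
Reactants: 7 but-2-yn-1-ol; 8 5-bromo-2-methylpent-2-ene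
Product: 11 (2Z)-2-(hydroxymethyl)-3,7-dimethylocta-2,6-dienal, via Grignard reagent 9 (not isolated), via alkenylmagnesium alkoxide 10 (not isolated)
Conditions: 8, Mg, THF, rt; then 7, Fe(acac)3 (10 mol %), THF, −20 → 0 °C; then DMF, 0 °C → rt; 1 M HCl
Reagents that add atoms: N,N-dimethylformamide, O=CN(C)C
Why: Iron-catalysed, alkoxide-directed syn-carbomagnesiation of a propargylic alcohol puts the alkyl group on the remote alkyne carbon and magnesium on the proximal one on the same side, so formylation of 10 with retention places the formyl group cis to the 4-methylpent-3-enyl chain and the hydroxymethyl group cis to methyl.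

Step 5
Reactants: 11 (2Z)-2-(hydroxymethyl)-3,7-dimethylocta-2,6-dienal
Product: 12 (2Z)-2-formyl-3,7-dimethylocta-2,6-dien-1-yl acetate
Conditions: Ac2O, pyridine, DMAP (cat.), CH2Cl2, 0 °C
Reagents that add atoms: acetic anhydride, CC(=O)OC(C)=O
Why: Standard acylation of a primary allylic alcohol, which turns the future C6 into an allylic acetate without touching the enal geometry.

Step 6
Reactants: 6 [2,4,6-trihydroxy-3,5-bis(3-methylbut-2-en-1-yl)phenyl]{3-[tri(propan-2-yl)silyloxy]phenyl}methanone; 12 (2Z)-2-formyl-3,7-dimethylocta-2,6-dien-1-yl acetate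
Product: 15 (E)-{(1S,5S,8S)-4-hydroxy-8-methyl-1,5-bis(3-methylbut-2-en-1-yl)-8-(4-methylpent-3-en-1-yl)-2,9-dioxo-3-{3-[tri(propan-2-yl)silyloxy]benzoyl}bicyclo[3.3.1]non-3-en-7-ylidene}methyl trifluoromethanesulfonate, via allylated dienone dipotassium salt 13 (not isolated), via bicyclic enolate dipotassium salt 14 (not isolated)
Conditions: KN(SiMe3)2 (3.0 equiv), THF, −78 °C; [Pd(C3H5)Cl]2 (2.5 mol %), DACH-phenyl Trost ligand (7.5 mol %, the antipode giving 13), 12, −40 °C; then −40 → 40 °C; then PhNTf2 (1.1 equiv), −78 → 0 °C; 1 M HCl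
Reagents that add atoms: N-phenylbis(trifluoromethanesulfonimide), O=S(=O)(N(c1ccccc1)S(=O)(=O)C(F)(F)F)C(F)(F)F
Why: Proposed new method: the tripotassium salt of 6 should be C-allylated at one of its two prenyl-bearing ring carbons by the 2-formyl-π-allylpalladium complex formed from 12 (attack at the CH2 terminus gives the C5–C6 bond, a quaternary C5 and the enal with unchanged geometry), the dianion 13 should then close ring B by Michael addition of the second prenyl-bearing carbon to the enal β-carbon (C1–C8 bond), and PhNTf2 should trap the aldehyde enolate 14 on oxygen. The closest known reaction types are the potassium amide-mediated alkylative dearomatization–annulation of 2-acyl-4,6-diprenylphloroglucinols with α-acetoxymethyl enals, which gives this type B bicyclo[3.3.1]nonane, the palladium-catalysed dearomative allylic annulation of the same phloroglucinols and the asymmetric allylic alkylation of prochiral enolates and naphtholates with this ligand class. Ring B (C1, C9, C5, C6, C7, C8) is closed by a 6-endo-trig Michael addition after an intermolecular allylic substitution. C5 is set by the chiral ligand, which tells apart the two faces of the reacting carbon in the planar nucleophile; C1 follows from C5 because the tether reaches C1 only on its own face; C8 follows from the fixed alkene geometry in a chair-like closure with a staggered forming C1–C8 bond, where the group cis to C6 (methyl) ends axial, anti to C2, and the group cis to the formyl carbon (4-methylpent-3-enyl) ends equatorial; C7 stays sp2, so no C7 epimers arise. The step needs C- and not O-allylation (O-allylation is reversible under palladium), closure from C1 and not from the aroyl-bearing C3 (favoured for the dipotassium dianion as in the known type B annulation) and no erosion at C8 by retro-Michael reaction or enal isomerization, which the absence of free amide base and the irreversible O-triflation are meant to prevent.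

Step 7
Reactants: 15 (E)-{(1S,5S,8S)-4-hydroxy-8-methyl-1,5-bis(3-methylbut-2-en-1-yl)-8-(4-methylpent-3-en-1-yl)-2,9-dioxo-3-{3-[tri(propan-2-yl)silyloxy]benzoyl}bicyclo[3.3.1]non-3-en-7-ylidene}methyl trifluoromethanesulfonate
Product: 16 (1S,5S,8S)-4-hydroxy-8-methyl-7-methylidene-1,5-bis(3-methylbut-2-en-1-yl)-8-(4-methylpent-3-en-1-yl)-3-{3-[tri(propan-2-yl)silyloxy]benzoyl}bicyclo[3.3.1]non-3-ene-2,9-dione
Conditions: Pd(OAc)2 (5 mol %), PPh3 (10 mol %), HCO2H, Bu3N, DMF, 60 °C
Reagents that add atoms: none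
Why: Palladium-catalysed formate reduction of an alkenyl triflate (oxidative addition, decarboxylation of the palladium formate, C–H reductive elimination) should turn the former formyl carbon into the exocyclic methylene carbon and leave the trisubstituted alkenes and the enol untouched.

Step 8
Reactants: 16 (1S,5S,8S)-4-hydroxy-8-methyl-7-methylidene-1,5-bis(3-methylbut-2-en-1-yl)-8-(4-methylpent-3-en-1-yl)-3-{3-[tri(propan-2-yl)silyloxy]benzoyl}bicyclo[3.3.1]non-3-ene-2,9-dione
Product: 18 (1S,5S,7S,8S)-4-hydroxy-8-methyl-1,5,7-tris(3-methylbut-2-en-1-yl)-8-(4-methylpent-3-en-1-yl)-3-{3-[tri(propan-2-yl)silyloxy]benzoyl}bicyclo[3.3.1]non-3-ene-2,9-dione, via alkylborane 17 (not isolated)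
Conditions: 9-BBN-H dimer (3 equiv of B–H), THF, 0 °C → rt; then 1-bromo-2-methylprop-1-ene, Pd(dppf)Cl2 (10 mol %), AsPh3, K3PO4 (3 M aq), DMF, rt → 40 °C
Reagents that add atoms: 1-bromo-2-methylprop-1-ene, CC(C)=CBr
Why: Hydroboration then B-alkyl Suzuki–Miyaura coupling, in which 9-BBN should add only to the 1,1-disubstituted exocyclic alkene (boron to CH2) and from the exo face because the endo face of C7 is covered by ring A and the aroyl group, so hydrogen enters C7 exo and the CH2–B arm, coupled with retention, becomes the endo prenyl group (7S); one equivalent of borane is consumed by the enol O–H.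

Step 9
Reactants: 18 (1S,5S,7S,8S)-4-hydroxy-8-methyl-1,5,7-tris(3-methylbut-2-en-1-yl)-8-(4-methylpent-3-en-1-yl)-3-{3-[tri(propan-2-yl)silyloxy]benzoyl}bicyclo[3.3.1]non-3-ene-2,9-dione
Product: 19 (1S,5S,7S,8S)-4-hydroxy-3-(3-hydroxybenzoyl)-8-methyl-1,5,7-tris(3-methylbut-2-en-1-yl)-8-(4-methylpent-3-en-1-yl)bicyclo[3.3.1]non-3-ene-2,9-dione
Conditions: Bu4NF, AcOH, THF, 0 °C
Reagents that add atoms: none
Why: Fluoride cleavage of an aryl silyl ether under acetic acid buffering, which should touch neither the alkenes nor the enolised triketone and no stereocenter.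

## Compound list

1 | benzene-1,3,5-triol (phloroglucinol) | Oc1cc(O)cc(O)c1 | starting material
2 | 3-hydroxybenzonitrile | N#Cc1cccc(O)c1 | starting material
3 | (3-hydroxyphenyl)(2,4,6-trihydroxyphenyl)methaniminium chloride | [NH2+]=C(c1cccc(O)c1)c1c(O)cc(O)cc1O.[Cl-] | intermediate (not isolated)
4 | (3-hydroxyphenyl)(2,4,6-trihydroxyphenyl)methanone | O=C(c1cccc(O)c1)c1c(O)cc(O)cc1O | intermediate
5 | (3-hydroxyphenyl)[2,4,6-trihydroxy-3,5-bis(3-methylbut-2-en-1-yl)phenyl]methanone | O=C(c1cccc(O)c1)c1c(O)c(CC=C(C)C)c(O)c(CC=C(C)C)c1O | intermediate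
6 | [2,4,6-trihydroxy-3,5-bis(3-methylbut-2-en-1-yl)phenyl]{3-[tri(propan-2-yl)silyloxy]phenyl}methanone | O=C(c1cccc(O[Si](C(C)C)(C(C)C)C(C)C)c1)c1c(O)c(CC=C(C)C)c(O)c(CC=C(C)C)c1O | intermediate
7 | but-2-yn-1-ol | CC#CCO | starting material
8 | 5-bromo-2-methylpent-2-ene | CC(C)=CCCBr | starting material
9 | (4-methylpent-3-en-1-yl)magnesium bromide | CC(C)=CCC[Mg]Br | intermediate (not isolated)
10 | (Z)-[1-(bromomagnesiooxy)-3,7-dimethylocta-2,6-dien-2-yl]magnesium bromide (magnesium cis to the 4-methylpent-3-enyl chain) | C/C(CCC=C(C)C)=C(/[Mg]Br)CO[Mg]Br | intermediate (not isolated)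
11 | (2Z)-2-(hydroxymethyl)-3,7-dimethylocta-2,6-dienal (formyl cis to the 4-methylpent-3-enyl chain) | O=C/C(CO)=C(/C)CCC=C(C)C | intermediate
12 | (2Z)-2-formyl-3,7-dimethylocta-2,6-dien-1-yl acetate | O=C/C(COC(C)=O)=C(/C)CCC=C(C)C | intermediate
13 | dipotassium salt of (6S)-6-[(2Z)-2-formyl-3,7-dimethylocta-2,6-dien-1-yl]-3,5-dihydroxy-2,6-bis(3-methylbut-2-en-1-yl)-4-{3-[tri(propan-2-yl)silyloxy]benzoyl}cyclohexa-2,4-dien-1-one | O=C/C(=C(/C)CCC=C(C)C)C[C@]1(CC=C(C)C)C(=O)C(CC=C(C)C)=C([O-])C(C(=O)c2cccc(O[Si](C(C)C)(C(C)C)C(C)C)c2)=C1[O-].[K+].[K+] | intermediate (not isolated)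
14 | dipotassium salt (C4 enolate and exocyclic C7 aldehyde enolate) of the (1S,5S,8S) bicyclic 7-carbaldehyde | CC(C)=CCC[C@@]1(C)/C(=C/[O-])C[C@]2(CC=C(C)C)C(=O)[C@@]1(CC=C(C)C)C(=O)C(C(=O)c1cccc(O[Si](C(C)C)(C(C)C)C(C)C)c1)=C2[O-].[K+].[K+] | intermediate (not isolated)
15 | (E)-{(1S,5S,8S)-4-hydroxy-8-methyl-1,5-bis(3-methylbut-2-en-1-yl)-8-(4-methylpent-3-en-1-yl)-2,9-dioxo-3-{3-[tri(propan-2-yl)silyloxy]benzoyl}bicyclo[3.3.1]non-3-en-7-ylidene}methyl trifluoromethanesulfonate (triflate oxygen syn to C6) | CC(C)=CCC[C@@]1(C)/C(=C/OS(=O)(=O)C(F)(F)F)C[C@]2(CC=C(C)C)C(=O)[C@@]1(CC=C(C)C)C(=O)C(C(=O)c1cccc(O[Si](C(C)C)(C(C)C)C(C)C)c1)=C2O | intermediate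
16 | (1S,5S,8S)-4-hydroxy-8-methyl-7-methylidene-1,5-bis(3-methylbut-2-en-1-yl)-8-(4-methylpent-3-en-1-yl)-3-{3-[tri(propan-2-yl)silyloxy]benzoyl}bicyclo[3.3.1]non-3-ene-2,9-dione | CC(C)=CCC[C@@]1(C)C(=C)C[C@]2(CC=C(C)C)C(=O)[C@@]1(CC=C(C)C)C(=O)C(C(=O)c1cccc(O[Si](C(C)C)(C(C)C)C(C)C)c1)=C2O | intermediate
17 | B-alkyl-9-borabicyclo[3.3.1]nonane at the endo C7 methylene arm, enol oxygen as its 9-BBN borinate | CC(C)=CCC[C@@]1(C)[C@@H](CB3C4CCCC3CCC4)C[C@]2(CC=C(C)C)C(=O)[C@@]1(CC=C(C)C)C(=O)C(C(=O)c1cccc(O[Si](C(C)C)(C(C)C)C(C)C)c1)=C2OB5C6CCCC5CCC6 | intermediate (not isolated)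
18 | (1S,5S,7S,8S)-4-hydroxy-8-methyl-1,5,7-tris(3-methylbut-2-en-1-yl)-8-(4-methylpent-3-en-1-yl)-3-{3-[tri(propan-2-yl)silyloxy]benzoyl}bicyclo[3.3.1]non-3-ene-2,9-dione | CC(C)=CCC[C@@]1(C)[C@@H](CC=C(C)C)C[C@]2(CC=C(C)C)C(=O)[C@@]1(CC=C(C)C)C(=O)C(C(=O)c1cccc(O[Si](C(C)C)(C(C)C)C(C)C)c1)=C2O | intermediate
19 | (1S,5S,7S,8S)-4-hydroxy-3-(3-hydroxybenzoyl)-8-methyl-1,5,7-tris(3-methylbut-2-en-1-yl)-8-(4-methylpent-3-en-1-yl)bicyclo[3.3.1]non-3-ene-2,9-dione | CC(C)=CCC[C@@]1(C)[C@@H](CC=C(C)C)C[C@]2(CC=C(C)C)C(=O)[C@@]1(CC=C(C)C)C(=O)C(C(=O)c1cccc(O)c1)=C2O | target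

## Step count and risks

Total step count: 9 (steps 1–3 arene fragment, steps 4–5 enal fragment, steps 6–9 after convergence).
Longest linear sequence: 7 steps (1, 2, 3, 6, 7, 8, 9).

Steps most likely to fail:

1. Step 6 (Proposed new method). What may go wrong: weak discrimination of the two enantiotopic faces in the palladium allylation or a competing uncatalysed alkylation (low enantiomeric purity), ring closure from the aroyl-bearing carbon instead of C1, or loss of stereochemical fidelity at C8 through reversible Michael addition. Fallback with known chemistry, from 6 and 12 back to 15: the established potassium amide alkylative dearomatization–annulation is run without palladium (KN(SiMe3)2, THF, 65 °C) and the enolate is trapped with PhNTf2 as before, which should give 15 together with its mirror image ent-15 F1. The racemate is then resolved through its acidic enol by fractional crystallization with the appropriate enantiomer of 1-phenylethanamine, which gives the 1-phenylethanaminium enolate salt of 15 F2, and 1 M HCl returns 15.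

2. Step 8. What may go wrong: hydroboration of the trisubstituted alkenes or reduction of a carbonyl group by excess borane, slow transmetalation of the hindered β-branched alkylborane, and protodeboronation. Fallback from 15 back to 18, bypassing 16: reductive carbonylation of the alkenyl triflate (Pd(PPh3)4, CO, Bu3SnH, THF, 50 °C) should give the exocyclic enal (E)-2-{(1S,5S,8S)-bicyclic-7-ylidene}acetaldehyde F3. Conjugate reduction with [(Ph3P)CuH]6, hydride entering C7 from the exo face, should give the endo acetaldehyde 2-[(1S,5S,7R,8S)-bicyclic-7-yl]acetaldehyde F4. Wittig olefination with isopropylidenetriphenylphosphorane (from isopropyltriphenylphosphonium iodide and n-BuLi) then gives 18.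

3. Step 4. What may go wrong: β-hydride elimination from the alkyl–iron intermediate of a Grignard reagent that carries β-hydrogens (hydromagnesiation instead of carbomagnesiation), and incomplete formylation of the hindered alkenylmagnesium species. Fallback from 8 back to 11, with the methyl Grignard reagent for which this carbomagnesiation is best established: alkylation of the dianion of prop-2-yn-1-ol with 8 (n-BuLi, THF/DMPU) gives 7-methyloct-6-en-2-yn-1-ol F5. Carbomagnesiation with MeMgBr and Fe(acac)3 followed by an iodine quench gives (2E)-2-iodo-3,7-dimethylocta-2,6-dien-1-ol F6 (iodine cis to methyl). Oxidation with MnO2 gives (2E)-2-iodo-3,7-dimethylocta-2,6-dienal F7, and Stille coupling with (tributylstannyl)methanol (Pd(PPh3)4, dioxane, 80 °C) returns 11 with the same geometry.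

## Further compounds

F1 | step 6 | ent-15, (E)-{(1R,5R,8R)-4-hydroxy-8-methyl-1,5-bis(3-methylbut-2-en-1-yl)-8-(4-methylpent-3-en-1-yl)-2,9-dioxo-3-{3-[tri(propan-2-yl)silyloxy]benzoyl}bicyclo[3.3.1]non-3-en-7-ylidene}methyl trifluoromethanesulfonate | CC(C)=CCC[C@]1(C)/C(=C/OS(=O)(=O)C(F)(F)F)C[C@@]2(CC=C(C)C)C(=O)[C@]1(CC=C(C)C)C(=O)C(C(=O)c1cccc(O[Si](C(C)C)(C(C)C)C(C)C)c1)=C2O
F2 | step 6 | 1-phenylethanaminium enolate salt of 15 (the cation is one enantiomer, drawn without its configuration) | CC(C)=CCC[C@@]1(C)/C(=C/OS(=O)(=O)C(F)(F)F)C[C@]2(CC=C(C)C)C(=O)[C@@]1(CC=C(C)C)C(=O)C(C(=O)c1cccc(O[Si](C(C)C)(C(C)C)C(C)C)c1)=C2[O-].CC([NH3+])c1ccccc1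
F3 | step 8 | (E)-2-{(1S,5S,8S)-4-hydroxy-8-methyl-1,5-bis(3-methylbut-2-en-1-yl)-8-(4-methylpent-3-en-1-yl)-2,9-dioxo-3-{3-[tri(propan-2-yl)silyloxy]benzoyl}bicyclo[3.3.1]non-3-en-7-ylidene}acetaldehyde | CC(C)=CCC[C@@]1(C)/C(=C/C=O)C[C@]2(CC=C(C)C)C(=O)[C@@]1(CC=C(C)C)C(=O)C(C(=O)c1cccc(O[Si](C(C)C)(C(C)C)C(C)C)c1)=C2O
F4 | step 8 | 2-[(1S,5S,7R,8S)-4-hydroxy-8-methyl-1,5-bis(3-methylbut-2-en-1-yl)-8-(4-methylpent-3-en-1-yl)-2,9-dioxo-3-{3-[tri(propan-2-yl)silyloxy]benzoyl}bicyclo[3.3.1]non-3-en-7-yl]acetaldehyde (side chain endo) | CC(C)=CCC[C@@]1(C)[C@@H](CC=O)C[C@]2(CC=C(C)C)C(=O)[C@@]1(CC=C(C)C)C(=O)C(C(=O)c1cccc(O[Si](C(C)C)(C(C)C)C(C)C)c1)=C2O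
F5 | step 4 | 7-methyloct-6-en-2-yn-1-ol | CC(C)=CCCC#CCO
F6 | step 4 | (2E)-2-iodo-3,7-dimethylocta-2,6-dien-1-ol | OC/C(I)=C(/C)CCC=C(C)C
F7 | step 4 | (2E)-2-iodo-3,7-dimethylocta-2,6-dienal | O=C/C(I)=C(/C)CCC=C(C)C
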